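**Retrosynthetic overview**

1. Feature: on the cyclohex-2-enone ring (C1 carbonyl, C2=C3, C4 secondary carbinol, C5 tertiary carbinol carrying the C19 chain, C6 methylene) the cis C4–O/C5–O pair with a carbon branch on C5 is the ipso,ortho cis-diol of benzoic acid, whose carboxyl carbon becomes C1' of the chain.
2. Endgame disconnections: acetonide off; C1 ketone from a C1 allylic alcohol; that alcohol and the C2=C3 bond from a 1,2-epoxy-3-ol by radical 1,3-transposition, run in the same tin hydride operation that removes the C1' oxygen; C1'–C2' from a C18 Grignard reagent and a C1' lactol.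
3. The lactol comes from a vinyl oxirane (epoxidation of the diene bond remote from the quaternary carbon, then 1,4-reductive opening, which puts the required hydrogen on C6) and this from the acetonide methyl ester of the enzymatic diol acid.
4. Rings: the only ring of the target is the benzene ring of benzoic acid, dearomatised in the key step; no carbocycle is built, and only temporary heterocycles (dioxolane, oxiranes, lactol) are closed and opened.
5. Side chain: 1,14-tetradecanediol and 1-butyne give (E)-1-bromooctadec-15-ene.

Key step: step 1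

Convention: in the steps the ring carbons keep the numbering of acid 2 (C1 quaternary carbinol, C2 secondary carbinol, then C3 to C6; these are target C5, C4, C3, C2, C1, C6); C1' is the former carboxyl carbon; α is the ring face of the two oxygens from step 1, β the other face.
Assumption: the configurations at C3 (6, 16–19), at C4/C5 of the epoxides (5, 17–19), at C5 of 20, at the lactol carbon of 7 and at C1' (16–19) are drawn as expected but are immaterial, because all these centres end as sp2 or CH2 carbons.

**Route**

Step 1
Reactants: 1 benzoic acid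
Product: 2 (1S,2R)-1,2-dihydroxycyclohexa-3,5-diene-1-carboxylic acid
Conditions: whole cells of Ralstonia eutropha B9 (Cupriavidus necator B9), PhCO2Na feed, fructose, mineral salts medium, air, pH 7, 30 °C; cold acidification, extraction
Reagents that add atoms: dioxygen, O=O
Why: Benzoate 1,2-dioxygenase is a Rieske non-haem iron dioxygenase: its reductase passes two electrons from NADH through the Rieske iron–sulfur cluster to a mononuclear iron centre, which binds O2 beside the bound benzoate and transfers both oxygen atoms to one face of the C1=C2 (ipso/ortho) bond, so the new C1–O and C2–O bonds are cis. The closest known reaction type is arene cis-dihydroxylation by toluene- and naphthalene-type Rieske dioxygenases, and benzoate is the native substrate of this enzyme, so no engineering is needed. No ring is closed; the step breaks aromaticity and forms two C–O bonds. Both new stereocentres (C1 S, C2 R) are set by the enzyme, whose carboxylate-binding pocket decides which ring face meets the iron-bound oxygen. The step needs ipso/ortho rather than ortho/meta regioselectivity and absolute facial selectivity, and both follow from the anchoring of the carboxylate in the active site. The diol should accumulate because strain B9 lacks the cis-diol dehydrogenase that would rearomatise it.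

Step 2
Reactants: 2 (1S,2R)-1,2-dihydroxycyclohexa-3,5-diene-1-carboxylic acid
Product: 3 (3aS,7aR)-2,2-dimethyl-3a,7a-dihydro-1,3-benzodioxole-3a-carboxylic acid (acetonide of 2)
Conditions: 2,2-dimethoxypropane, TsOH (cat.), acetone, rt
Reagents that add atoms: 2,2-dimethoxypropane, COC(C)(C)OC
Why: Acid-catalysed transketalisation closes a five-membered dioxolane on the cis-1,2-diol without touching either stereocentre, and the anhydrous, only mildly acidic medium avoids the dehydrative rearomatisation to which 2 is prone.

Step 3
Reactants: 3 (3aS,7aR)-2,2-dimethyl-3a,7a-dihydro-1,3-benzodioxole-3a-carboxylic acid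
Product: 4 methyl (3aS,7aR)-2,2-dimethyl-3a,7a-dihydro-1,3-benzodioxole-3a-carboxylate
Conditions: MeI, K2CO3, DMF, rt
Reagents that add atoms: iodomethane, CI
Why: SN2 O-methylation of the potassium carboxylate; the base is too weak to affect the diene and no stereocentre is involved.

Step 4
Reactants: 4 methyl (3aS,7aR)-2,2-dimethyl-3a,7a-dihydro-1,3-benzodioxole-3a-carboxylate
Product: 5 methyl 3β,4β-epoxy-1α,2α-(isopropylidenedioxy)cyclohex-5-ene-1β-carboxylate
Conditions: mCPBA (1.05 equiv), NaHCO3, CH2Cl2, 0 °C
Reagents that add atoms: 3-chloroperoxybenzoic acid, OOC(=O)c1cccc(Cl)c1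
Why: Prilezhaev epoxidation should take the C3=C4 bond, because C5=C6 is deactivated and shielded by the adjacent quaternary C1 with its ester, and the peracid should approach anti to the dioxolane (β face); the two epoxide centres are lost again later.

Step 5
Reactants: 5 methyl 3β,4β-epoxy-1α,2α-(isopropylidenedioxy)cyclohex-5-ene-1β-carboxylate
Product: 6 methyl 3β-hydroxy-1α,2α-(isopropylidenedioxy)cyclohex-4-ene-1β-carboxylate
Conditions: SmI2 (2.5 equiv), THF, MeOH, −90 °C
Reagents that add atoms: none
Why: Single-electron reduction of the vinyl oxirane by divalent samarium cleaves the allylic C4–O bond, and the allylsamarium held at C4 beside the trivalent samarium alkoxide is protonated by methanol at the far terminus C6 (1,4-reductive opening of a vinyl epoxide), which puts the hydrogen the target needs on C6 while the ester is inert at this temperature; C3 keeps its β C–O bond.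

Step 6
Reactants: 6 methyl 3β-hydroxy-1α,2α-(isopropylidenedioxy)cyclohex-4-ene-1β-carboxylate
Product: 7 bridged lactol of the C1' aldehyde on the C3β oxygen (1α,2α-isopropylidenedioxy-6-oxabicyclo[3.2.1]oct-3-en-7-ol core; anomer mixture)
Conditions: i-Bu2AlH (3 equiv), CH2Cl2, −78 °C; MeOH, then aq. KNaC4H4O6
Reagents that add atoms: none
Why: Partial reduction of the ester by i-Bu2AlH stops at the aluminium hemiacetal at −78 °C, and on work-up the aldehyde is captured by the cis (1,3-diaxial) C3 hydroxyl as a five-membered lactol, which also guards it against over-reduction; the anomeric centre is lost in step 11.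

Step 7
Reactants: 8 1,14-tetradecanediol
Product: 9 14-bromotetradecan-1-ol
Conditions: 48% aq. HBr, toluene, reflux
Reagents that add atoms: hydrogen bromide, Br
Why: Acid-mediated SN2 substitution of one hydroxyl; in the two-phase toluene system the bromo alcohol is extracted away from the acid, which favours monobromination.

Step 8
Reactants: 9 14-bromotetradecan-1-ol; 10 1-butyne
Product: 12 octadec-15-yn-1-ol, via but-1-ynyllithium 11 (not isolated)
Conditions: 10 (3 equiv), n-BuLi (2.6 equiv), THF, −78 °C; DMPU, then 9, −78 °C → rt; aq. NH4Cl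
Reagents that add atoms: none
Why: Deprotonation of the terminal alkyne and SN2 alkylation of the lithium acetylide by the primary bromide in THF/DMPU; one further equivalent of acetylide carries the hydroxyl as its lithium alkoxide.

Step 9
Reactants: 12 octadec-15-yn-1-ol
Product: 13 (E)-octadec-15-en-1-ol
Conditions: Li, liquid NH3/THF, −33 °C; NH4Cl
Reagents that add atoms: none
Why: Dissolving-metal reduction of the internal alkyne runs through the trans vinyl radical anion and vinyl anion, so protonation by ammonia should give the E alkene (C16'=C17' of the target).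

Step 10
Reactants: 13 (E)-octadec-15-en-1-ol
Product: 14 (E)-1-bromooctadec-15-ene
Conditions: CBr4, PPh3, CH2Cl2, 0 °C
Reagents that add atoms: tetrabromomethane, BrC(Br)(Br)Br
Why: Appel reaction: the alkoxyphosphonium ion is displaced by bromide in an SN2 step that leaves the remote E alkene alone.

Step 11
Reactants: 7 bridged lactol; 14 (E)-1-bromooctadec-15-ene
Product: 16 1β-[(16E)-1-hydroxynonadec-16-enyl]-1α,2α-(isopropylidenedioxy)cyclohex-4-en-3β-ol (C1' epimers), via (E)-octadec-15-enylmagnesium bromide 15 (not isolated)
Conditions: 14, Mg, THF, 40 °C; then 7 (3 equiv of 15 per 7), THF, 0 °C → rt; aq. NH4Cl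
Reagents that add atoms: none
Why: Grignard addition to a lactol: the first equivalent deprotonates it, and the ring-opened magnesium alkoxide aldehyde (non-enolisable, C1 is quaternary) takes up the second to form the C1'–C2' bond; the C1' carbinol centre is not controlled because its oxygen is removed in step 14.

Step 12
Reactants: 16 1β-[(16E)-1-hydroxynonadec-16-enyl]-1α,2α-(isopropylidenedioxy)cyclohex-4-en-3β-ol
Product: 17 4β,5β-epoxy-1β-[(16E)-1-hydroxynonadec-16-enyl]-1α,2α-(isopropylidenedioxy)cyclohexan-3β-ol
Conditions: VO(acac)2 (5 mol %), t-BuOOH (1.5 equiv), CH2Cl2, 0 °C → rt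
Reagents that add atoms: tert-butyl hydroperoxide, CC(C)(C)OO
Why: Vanadium-catalysed hydroxyl-directed epoxidation delivers oxygen from the alkylperoxo vanadate bound to the allylic C3 hydroxyl, syn to it (β face), and therefore leaves the remote chain alkene untouched.

Step 13
Reactants: 17 4β,5β-epoxy-1β-[(16E)-1-hydroxynonadec-16-enyl]-1α,2α-(isopropylidenedioxy)cyclohexan-3β-ol
Product: 19 O3,O1'-bis(S-methyl dithiocarbonate) of 17 (bis-xanthate), via disodium bis(dithiocarbonate) 18 (not isolated)
Conditions: NaH (4 equiv), THF, 0 °C; CS2 (excess), rt; then MeI (excess)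
Reagents that add atoms: carbon disulfide, S=C=S; iodomethane, CI
Why: Xanthate formation: both secondary sodium alkoxides add to CS2 and the dithiocarbonate salts are S-methylated; the cis relation of the C3 alkoxide and the oxirane rules out a Payne rearrangement.

Step 14
Reactants: 19 bis-xanthate
Product: 20 1β-[(16E)-nonadec-16-enyl]-1α,2α-(isopropylidenedioxy)cyclohex-3-en-5β-ol
Conditions: Bu3SnH (6 equiv, about 0.3 M), AIBN (cat.), toluene, 90 °C
Reagents that add atoms: none
Why: One radical chain does two jobs: Barton–McCombie deoxygenation turns C1' into a methylene, and the C3 radical from the second xanthate opens the adjacent oxirane (oxiranylcarbinyl radical fragmentation, the radical counterpart of the Wharton transposition) to give the C3=C4 alkene and a C5 alkoxyl radical that is reduced by Bu3SnH, kept concentrated to outrun β-scission; C5 keeps the β C–O bond of the epoxide.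

Step 15
Reactants: 20 1β-[(16E)-nonadec-16-enyl]-1α,2α-(isopropylidenedioxy)cyclohex-3-en-5β-ol
Product: 21 4,5-O-isopropylidene derivative of 22 (acetonide enone)
Conditions: activated MnO2 (excess), CH2Cl2, rt
Reagents that add atoms: none
Why: MnO2 oxidation of the only hydroxyl, which is allylic, gives the enone without touching the isolated chain alkene or the acetonide.

Step 16
Reactants: 21 acetonide enone
Product: 22 (4R,5S)-4,5-dihydroxy-5-[(16E)-nonadec-16-enyl]cyclohex-2-en-1-one (target)
Conditions: TFA/H2O/THF, 0 °C, short reaction time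
Reagents that add atoms: none
Why: Acid-catalysed hydrolysis of the ketal, run cold and briefly so that the tertiary β-hydroxy ketone does not dehydrate; both carbinol centres keep the configuration set in step 1.

**Compound list**

1 | benzoic acid | OC(=O)c1ccccc1 | starting material
2 | (1S,2R)-1,2-dihydroxycyclohexa-3,5-diene-1-carboxylic acid | OC(=O)[C@]1(O)C=CC=C[C@H]1O | intermediate
3 | (3aS,7aR)-2,2-dimethyl-3a,7a-dihydro-1,3-benzodioxole-3a-carboxylic acid | OC(=O)[C@]1(OC(C)(C)O2)C=CC=C[C@H]12 | intermediate
4 | methyl (3aS,7aR)-2,2-dimethyl-3a,7a-dihydro-1,3-benzodioxole-3a-carboxylate | COC(=O)[C@]1(OC(C)(C)O2)C=CC=C[C@H]12 | intermediate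
5 | methyl 3β,4β-epoxy-1α,2α-(isopropylidenedioxy)cyclohex-5-ene-1β-carboxylate | COC(=O)[C@]1(OC(C)(C)O2)C=C[C@@H]3O[C@@H]3[C@H]12 | intermediate
6 | methyl 3β-hydroxy-1α,2α-(isopropylidenedioxy)cyclohex-4-ene-1β-carboxylate | COC(=O)[C@]1(OC(C)(C)O2)CC=C[C@H](O)[C@H]12 | intermediate
7 | bridged lactol, C1'H(OH) on C1β bonded to the C3β oxygen, 1α,2α-acetonide, C4=C5 (anomer mixture) | OC3[C@]1(OC(C)(C)O2)CC=C[C@H](O3)[C@H]12 | intermediate
8 | 1,14-tetradecanediol | OCCCCCCCCCCCCCCO | starting material
9 | 14-bromotetradecan-1-ol | OCCCCCCCCCCCCCCBr | intermediate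
10 | 1-butyne | CCC#C | starting material
11 | but-1-ynyllithium | [Li]C#CCC | intermediate (not isolated)
12 | octadec-15-yn-1-ol | CCC#CCCCCCCCCCCCCCCO | intermediate
13 | (E)-octadec-15-en-1-ol | CC/C=C/CCCCCCCCCCCCCCO | intermediate
14 | (E)-1-bromooctadec-15-ene | CC/C=C/CCCCCCCCCCCCCCBr | intermediate
15 | (E)-octadec-15-enylmagnesium bromide | CC/C=C/CCCCCCCCCCCCCC[Mg]Br | intermediate (not isolated)
16 | 1β-[(16E)-1-hydroxynonadec-16-enyl]-1α,2α-(isopropylidenedioxy)cyclohex-4-en-3β-ol (C1' epimers) | CC/C=C/CCCCCCCCCCCCCCC(O)[C@]1(OC(C)(C)O2)CC=C[C@H](O)[C@H]12 | intermediate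
17 | 4β,5β-epoxy-1β-[(16E)-1-hydroxynonadec-16-enyl]-1α,2α-(isopropylidenedioxy)cyclohexan-3β-ol | CC/C=C/CCCCCCCCCCCCCCC(O)[C@]1(OC(C)(C)O2)C[C@@H]3O[C@@H]3[C@H](O)[C@H]12 | intermediate
18 | disodium O3,O1'-bis(dithiocarbonate) of 17 | [Na+].[Na+].CC/C=C/CCCCCCCCCCCCCCC(OC(=S)[S-])[C@]1(OC(C)(C)O2)C[C@@H]3O[C@@H]3[C@H](OC(=S)[S-])[C@H]12 | intermediate (not isolated)
19 | O3,O1'-bis(S-methyl dithiocarbonate) of 17 (bis-xanthate) | CC/C=C/CCCCCCCCCCCCCCC(OC(=S)SC)[C@]1(OC(C)(C)O2)C[C@@H]3O[C@@H]3[C@H](OC(=S)SC)[C@H]12 | intermediate
20 | 1β-[(16E)-nonadec-16-enyl]-1α,2α-(isopropylidenedioxy)cyclohex-3-en-5β-ol | CC/C=C/CCCCCCCCCCCCCCC[C@]1(OC(C)(C)O2)C[C@H](O)C=C[C@H]12 | intermediate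
21 | 4,5-O-isopropylidene derivative of 22 (configuration as in 22) | CC/C=C/CCCCCCCCCCCCCCC[C@]1(OC(C)(C)O2)CC(=O)C=C[C@H]12 | intermediate
22 | (4R,5S)-4,5-dihydroxy-5-[(16E)-nonadec-16-enyl]cyclohex-2-en-1-one | CC/C=C/CCCCCCCCCCCCCCC[C@]1(O)CC(=O)C=C[C@H]1O | target

**Step count**

Total: 16 steps (12 on the main line, 4 for the side chain). Longest linear sequence: 12 steps (steps 1–6 and 11–16).

**Steps most likely to fail**

Step 5. What may go wrong: protonation of the allylsamarium at C4 instead of C6, or loss of the C1 dioxolane oxygen from the C6 carbanion followed by aromatisation. The fallback sets out from 5 and comes back at 7, and uses hydride delivery instead of electron transfer. Excess i-Bu2AlH in toluene (−78 → 0 °C) should reduce the ester to the primary alcohol and, bound to the oxirane oxygen, deliver hydride syn to C6 (SN2′ opening), giving 1β-(hydroxymethyl)-1α,2α-(isopropylidenedioxy)cyclohex-4-en-3β-ol F1. TEMPO with PhI(OAc)2 oxidises the primary alcohol, and the lactol formed with the cis C3 hydroxyl goes on to the bridged γ-lactone F2. i-Bu2AlH at −78 °C then reduces F2 to lactol 7.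

Step 14. What may go wrong: ring-opening β-scission of the C5 alkoxyl radical before it is reduced, or incomplete reduction at the hindered C1' centre. The fallback sets out from 16 and comes back at 21, and carries out the 1,3-transposition by ionic chemistry. MnO2 oxidises only the allylic C3 hydroxyl of 16 to the cyclohex-4-en-3-one F3. Weitz–Scheffer epoxidation (t-BuOOH, DBU, CH2Cl2) gives the 4,5-epoxy-3-ketone F4. Wharton transposition (N2H4·H2O, AcOH cat., MeOH) gives the cyclohex-3-en-5-ol that still carries the C1' hydroxyl F5. MnO2 again gives the C1'-hydroxy enone F6. 1,1'-Thiocarbonyldiimidazole (DMAP, 1,2-dichloroethane, reflux) gives its C1' imidazolylthiocarbonyl ester F7, and Barton–McCombie reduction (Bu3SnH, AIBN) returns to 21.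

Step 16. What may go wrong: acid-promoted loss of the tertiary hydroxyl β to the ketone, followed by aromatisation to a 3-alkylphenol. The fallback sets out from 20 and comes back at 22, and unmasks the diol before the ketone exists. Aqueous AcOH (40 °C) removes the acetonide while C5 is still a carbinol, giving the 1,2,5-triol F8. PhB(OH)2 (toluene, molecular sieves) ties up the cis-1,2-diol as the cyclic phenylboronate F9; the C5 hydroxyl, trans to the C1 oxygen, cannot take part. MnO2 gives the boronate-protected enone F10, and exchange with pinacol under neutral conditions releases 22.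

**Further compounds**

F1 | step 5 | 1β-(hydroxymethyl)-1α,2α-(isopropylidenedioxy)cyclohex-4-en-3β-ol | OC[C@]1(OC(C)(C)O2)CC=C[C@H](O)[C@H]12
F2 | step 5 | bridged γ-lactone (7-oxo analogue of lactol 7) | O=C3[C@]1(OC(C)(C)O2)CC=C[C@H](O3)[C@H]12
F3 | step 14 | 1β-[(16E)-1-hydroxynonadec-16-enyl]-1α,2α-(isopropylidenedioxy)cyclohex-4-en-3-one | CC/C=C/CCCCCCCCCCCCCCC(O)[C@]1(OC(C)(C)O2)CC=CC(=O)[C@H]12
F4 | step 14 | 4,5-epoxy-1β-[(16E)-1-hydroxynonadec-16-enyl]-1α,2α-(isopropylidenedioxy)cyclohexan-3-one (epoxide face not critical) | CC/C=C/CCCCCCCCCCCCCCC(O)[C@]1(OC(C)(C)O2)CC3OC3C(=O)[C@H]12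
F5 | step 14 | 1β-[(16E)-1-hydroxynonadec-16-enyl]-1α,2α-(isopropylidenedioxy)cyclohex-3-en-5-ol (C5 epimer not critical) | CC/C=C/CCCCCCCCCCCCCCC(O)[C@]1(OC(C)(C)O2)CC(O)C=C[C@H]12
F6 | step 14 | C1'-hydroxy derivative of 21 | CC/C=C/CCCCCCCCCCCCCCC(O)[C@]1(OC(C)(C)O2)CC(=O)C=C[C@H]12
F7 | step 14 | O-(imidazol-1-ylthiocarbonyl) derivative of F6 | CC/C=C/CCCCCCCCCCCCCCC(OC(=S)n3ccnc3)[C@]1(OC(C)(C)O2)CC(=O)C=C[C@H]12
F8 | step 16 | 1β-[(16E)-nonadec-16-enyl]cyclohex-3-ene-1α,2α,5β-triol | CC/C=C/CCCCCCCCCCCCCCC[C@]1(O)C[C@H](O)C=C[C@H]1O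
F9 | step 16 | cyclic phenylboronate of F8 on the 1α,2α-diol | CC/C=C/CCCCCCCCCCCCCCC[C@]1(OB(c3ccccc3)O2)C[C@H](O)C=C[C@H]12
F10 | step 16 | cyclic phenylboronate of 22 | CC/C=C/CCCCCCCCCCCCCCC[C@]1(OB(c3ccccc3)O2)CC(=O)C=C[C@H]12
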